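**Strategy.** Everything rests on cutting the C1–C14 bond of the 14-membered ring. Because the C1 stereocentre carries the exocyclic C15=C16 methylene beside ring carbon C14, the array C14–C1–C15=C16 is the retron of an ester enolate Claisen rearrangement. An 18-membered lactone that ties a carboxyl carbon on C14 (C22) to the C16 allylic oxygen is enolised with a chiral bromoborane; a single [3,3] shift then forms C1–C14, sets C1, contracts the ring to the carbocycle and releases the methylene. The lactone is made from an open-chain hydroxy acid with four stereodefined trisubstituted olefins; the surplus carboxyl is removed afterwards by radical decarboxylation.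

Key step: step 20

Atom labels: ring C1 (stereocentre), C2, C3=C4, C5, C6, C7=C8, C9, C10, C11=C12, C13, C14; side chain C15(=C16)–C17–C18–C19=C20; C21 is the oxygenated carbon on C4; C22 is the carboxyl carbon on C14 until step 21.

Protecting groups: C21–O is carried as the tert-butyldiphenylsilyl (TBDPS) ether, C16–O for a time as the tert-butyldimethylsilyl (TBS) ether and C9–O as the triethylsilyl (TES) ether, so that each can be removed beside the more robust ones.

Assumption: the (S,S)-diazaborolidine is taken to open the enolate face that leads to (1S,14S)-34; if the sense of induction is the opposite one, the equally available (R,R)-reagent is used and nothing else changes.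

**Step 1**
Reactants: 1 5-bromo-2-methylpent-2-ene
Product: 2 (E)-5-bromo-2-methylpent-2-en-1-ol
Conditions: SeO2 (0.5 equiv), t-BuOOH, salicylic acid (cat.), CH2Cl2, rt; crude treated with NaBH4 (0.3 equiv), MeOH, 0 °C
Reagents that add atoms: selenium dioxide O=[Se]=O; tert-butyl hydroperoxide CC(C)(C)OO
Why: Riley allylic oxidation (ene reaction, then [2,3]-shift) of a gem-dimethyl trisubstituted olefin hydroxylates the methyl group trans to the chain, so the (E)-alcohol (C7=C8 geometry, C9–OH) should form while the primary bromide is untouched; the borohydride returns any over-oxidised enal.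

**Step 2**
Reactants: 2 (E)-5-bromo-2-methylpent-2-en-1-ol
Product: 3 (E)-(5-bromo-2-methylpent-2-enyloxy)triethylsilane
Conditions: Et3SiCl, imidazole, CH2Cl2, 0 °C
Reagents that add atoms: chlorotriethylsilane CC[Si](Cl)(CC)CC
Why: Standard silylation of a primary allylic alcohol gives an ether that tolerates Grignard formation and is the most labile of the three silyl groups used.

**Step 3**
Reactants: 3 (E)-(5-bromo-2-methylpent-2-enyloxy)triethylsilane, 4 propargyl alcohol, 5 3-bromo-1-(trimethylsilyl)prop-1-yne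
Product: 8 (2Z)-2-[(3E)-4-methyl-5-(triethylsilyloxy)pent-3-enyl]-6-(trimethylsilyl)hex-2-en-5-yn-1-ol, via Grignard reagent 6 (not isolated), via alkenylmagnesium alkoxide 7 (not isolated)
Conditions: Mg, THF, 40 °C (2.5 equiv of 6); 4, CuI (10 mol%), Et2O–THF, −10 °C → rt; then 5 (2 equiv), 0 °C → rt; aq. NH4Cl
Reagents that add atoms: none
Why: CuI-catalysed anti-carbomagnesiation of the propargylic alkoxide places C5 on C4 and magnesium on C3 inside a five-membered chelate, and copper-mediated SN2 alkylation of that alkenylmagnesium by the silylated propargylic bromide (the silyl group blocks the SN2′ allene path) retains the geometry, so C2 ends cis to the C21 hydroxymethyl group.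

**Step 4**
Reactants: 8 (2Z)-2-[(3E)-4-methyl-5-(triethylsilyloxy)pent-3-enyl]-6-(trimethylsilyl)hex-2-en-5-yn-1-ol
Product: 9 (2Z)-1-(tert-butyldiphenylsilyloxy)-2-[(3E)-4-methyl-5-(triethylsilyloxy)pent-3-enyl]-6-(trimethylsilyl)hex-2-en-5-yne
Conditions: t-BuPh2SiCl, imidazole, DMF, rt
Reagents that add atoms: tert-butylchlorodiphenylsilane CC(C)(C)[Si](Cl)(c1ccccc1)c1ccccc1
Why: Silylation of the only free hydroxyl (C21–OH) installs the robust ether that stays until the last step.

**Step 5**
Reactants: 9 (2Z)-1-(tert-butyldiphenylsilyloxy)-2-[(3E)-4-methyl-5-(triethylsilyloxy)pent-3-enyl]-6-(trimethylsilyl)hex-2-en-5-yne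
Product: 10 (2Z)-1-(tert-butyldiphenylsilyloxy)-2-[(3E)-4-methyl-5-(triethylsilyloxy)pent-3-enyl]hex-2-en-5-yne
Conditions: K2CO3 (0.3 equiv), MeOH–THF, 0 °C → rt, short reaction time
Reagents that add atoms: none
Why: Methanolic carbonate cleaves the C(sp)–Si bond (protiodesilylation of an alkynylsilane) much faster than it attacks alkyl silyl ethers, and the brief mild exposure should not isomerise the skipped enyne.

**Step 6**
Reactants: 10 (2Z)-1-(tert-butyldiphenylsilyloxy)-2-[(3E)-4-methyl-5-(triethylsilyloxy)pent-3-enyl]hex-2-en-5-yne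
Product: 12 (5Z)-7-(tert-butyldiphenylsilyloxy)-6-[(3E)-4-methyl-5-(triethylsilyloxy)pent-3-enyl]hept-5-en-2-yn-1-ol, via lithium acetylide 11 (not isolated)
Conditions: n-BuLi (1.05 equiv), THF, −78 °C; (CH2O)n, −78 °C → rt; aq. NH4Cl
Reagents that add atoms: formaldehyde (as paraformaldehyde) C=O
Why: Kinetic deprotonation of the terminal alkyne (far more acidic than the C2 methylene) and 1,2-addition of the acetylide to formaldehyde add C16 as the propargylic alcohol.

**Step 7**
Reactants: 12 (5Z)-7-(tert-butyldiphenylsilyloxy)-6-[(3E)-4-methyl-5-(triethylsilyloxy)pent-3-enyl]hept-5-en-2-yn-1-ol, 1 5-bromo-2-methylpent-2-ene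
Product: 15 (2E,5Z)-7-(tert-butyldiphenylsilyloxy)-2-(4-methylpent-3-enyl)-6-[(3E)-4-methyl-5-(triethylsilyloxy)pent-3-enyl]hepta-2,5-dien-1-ol, via homoprenylmagnesium bromide 13 (not isolated), via alkenylmagnesium alkoxide 14 (not isolated)
Conditions: 1, Mg, THF (4 equiv of 13); 12, CuI (20 mol%), THF–Et2O, rt → 45 °C; aq. NH4Cl
Reagents that add atoms: none
Why: A second CuI-catalysed anti-carbomagnesiation, now of an internal 2-alkyn-1-ol, delivers the alkyl group to C15 and magnesium to C1 from opposite faces under alkoxide chelation, so protonolysis should give the olefin with C2 trans to the C16 hydroxymethyl group (E) while the silyl ethers are inert.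

**Step 8**
Reactants: 15 (2E,5Z)-7-(tert-butyldiphenylsilyloxy)-2-(4-methylpent-3-enyl)-6-[(3E)-4-methyl-5-(triethylsilyloxy)pent-3-enyl]hepta-2,5-dien-1-ol
Product: 16 (2E,5Z)-1-(tert-butyldimethylsilyloxy)-7-(tert-butyldiphenylsilyloxy)-2-(4-methylpent-3-enyl)-6-[(3E)-4-methyl-5-(triethylsilyloxy)pent-3-enyl]hepta-2,5-diene
Conditions: t-BuMe2SiCl, imidazole, DMF, rt
Reagents that add atoms: tert-butylchlorodimethylsilane CC(C)(C)[Si](C)(C)Cl
Why: Silylation masks C16–OH so that only the C9 oxygen can be activated next.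

**Step 9**
Reactants: 16 (2E,5Z)-1-(tert-butyldimethylsilyloxy)-7-(tert-butyldiphenylsilyloxy)-2-(4-methylpent-3-enyl)-6-[(3E)-4-methyl-5-(triethylsilyloxy)pent-3-enyl]hepta-2,5-diene
Product: 17 (2E,6Z,9E)-10-[(tert-butyldimethylsilyloxy)methyl]-6-[(tert-butyldiphenylsilyloxy)methyl]-2,14-dimethylpentadeca-2,6,9,13-tetraen-1-ol
Conditions: PPTS (0.1 equiv), MeOH–CH2Cl2, 0 °C
Reagents that add atoms: none
Why: Acid-catalysed methanolysis discriminates silyl ethers by bulk at silicon, so the TES ether at C9 should be solvolysed well before the TBS and TBDPS ethers.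

**Step 10**
Reactants: 17 (2E,6Z,9E)-10-[(tert-butyldimethylsilyloxy)methyl]-6-[(tert-butyldiphenylsilyloxy)methyl]-2,14-dimethylpentadeca-2,6,9,13-tetraen-1-ol
Product: 18 (2E,6Z,9E)-1-bromo-10-[(tert-butyldimethylsilyloxy)methyl]-6-[(tert-butyldiphenylsilyloxy)methyl]-2,14-dimethylpentadeca-2,6,9,13-tetraene
Conditions: CBr4, PPh3, 2,6-lutidine, CH2Cl2, 0 °C
Reagents that add atoms: carbon tetrabromide BrC(Br)(Br)Br
Why: Appel bromination of a primary allylic alcohol proceeds by SN2 displacement of the oxyphosphonium group without allylic transposition, so the C7=C8 geometry is kept and the silyl ethers survive the neutral, cold conditions.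

**Step 11**
Reactants: 19 nerol
Product: 20 neryl chloride, (Z)-1-chloro-3,7-dimethylocta-2,6-diene
Conditions: N-chlorosuccinimide, Me2S, CH2Cl2, −30 → 0 °C
Reagents that add atoms: N-chlorosuccinimide O=C1CCC(=O)N1Cl
Why: Corey–Kim chlorination converts the allylic alcohol through an alkoxysulfonium salt into the primary chloride by SN2, without allylic shift or loss of the Z geometry (C11=C12).

**Step 12**
Reactants: 20 neryl chloride
Product: 21 neryl phenyl sulfone, (Z)-(3,7-dimethylocta-2,6-dienylsulfonyl)benzene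
Conditions: PhSO2Na, DMF, rt
Reagents that add atoms: sodium benzenesulfinate [Na+].[O-]S(=O)c1ccccc1
Why: S-Alkylation of the sulfinate by the primary allylic chloride (SN2) gives the allylic sulfone that will make C10 nucleophilic.

**Step 13**
Reactants: 21 neryl phenyl sulfone
Product: 22 (Z)-[5-(3,3-dimethyloxiran-2-yl)-3-methylpent-2-enylsulfonyl]benzene (racemic)
Conditions: mCPBA (1.0 equiv), NaHCO3, CH2Cl2, 0 °C
Reagents that add atoms: 3-chloroperbenzoic acid OOC(=O)c1cccc(Cl)c1
Why: Prilezhaev epoxidation is electrophilic and should take the remote trisubstituted olefin in preference to the olefin deactivated by the allylic sulfonyl group.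

**Step 14**
Reactants: 22 (Z)-[5-(3,3-dimethyloxiran-2-yl)-3-methylpent-2-enylsulfonyl]benzene
Product: 24 (Z)-4-methyl-6-(phenylsulfonyl)hex-4-enal, via vicinal diol 23 (not isolated)
Conditions: H5IO6, THF–H2O, 0 °C → rt
Reagents that add atoms: none
Why: Periodic acid hydrates the epoxide and cleaves the resulting glycol (Malaprade cleavage), excising acetone and leaving the aldehyde carbon that becomes C22.

**Step 15**
Reactants: 24 (Z)-4-methyl-6-(phenylsulfonyl)hex-4-enal
Product: 25 (Z)-4-methyl-6-(phenylsulfonyl)hex-4-enoic acid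
Conditions: NaClO2, NaH2PO4, 2-methylbut-2-ene, t-BuOH–H2O, rt
Reagents that add atoms: sodium chlorite [Na+].[O-]Cl=O
Why: Pinnick oxidation converts the aldehyde into the acid chemoselectively, the scavenger olefin removing hypochlorous acid before it can reach the substrate olefin.

**Step 16**
Reactants: 25 (Z)-4-methyl-6-(phenylsulfonyl)hex-4-enoic acid, 18 (2E,6Z,9E)-1-bromo-10-[(tert-butyldimethylsilyloxy)methyl]-6-[(tert-butyldiphenylsilyloxy)methyl]-2,14-dimethylpentadeca-2,6,9,13-tetraene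
Product: 27 (4Z,8E,12Z,15E)-16-[(tert-butyldimethylsilyloxy)methyl]-12-[(tert-butyldiphenylsilyloxy)methyl]-4,8,20-trimethyl-6-(phenylsulfonyl)henicosa-4,8,12,15,19-pentaenoic acid (racemic at C10), via dilithio dianion 26 (not isolated)
Conditions: 25 (1.3 equiv), LiN(i-Pr)2 (2.7 equiv), THF–DMPU, −78 °C; 18, −78 → −30 °C; aq. citric acid
Reagents that add atoms: none
Why: Two equivalents of amide base give the carboxylate/α-sulfonyl carbanion, whose soft carbanion is alkylated at C10 by the primary allylic bromide (SN2 alkylation of an allylic sulfone anion), forming C9–C10 without touching any olefin geometry; the C10 stereocentre is racemic and disappears in step 17.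

**Step 17**
Reactants: 27 (4Z,8E,12Z,15E)-16-[(tert-butyldimethylsilyloxy)methyl]-12-[(tert-butyldiphenylsilyloxy)methyl]-4,8,20-trimethyl-6-(phenylsulfonyl)henicosa-4,8,12,15,19-pentaenoic acid
Product: 28 (4Z,8E,12Z,15E)-16-[(tert-butyldimethylsilyloxy)methyl]-12-[(tert-butyldiphenylsilyloxy)methyl]-4,8,20-trimethylhenicosa-4,8,12,15,19-pentaenoic acid
Conditions: PdCl2(dppp) (10 mol%), LiBHEt3 (6 equiv), THF, 0 °C; aq. citric acid
Reagents that add atoms: none
Why: Palladium-catalysed reductive desulfonylation: zerovalent palladium ionises the allylic sulfone to a π-allyl complex that takes hydride at the less substituted terminus C10, so C11=C12 should stay in place and, with the chelating diphosphine, keep its Z geometry; the carboxylate and silyl ethers are inert to the borohydride.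

**Step 18**
Reactants: 28 (4Z,8E,12Z,15E)-16-[(tert-butyldimethylsilyloxy)methyl]-12-[(tert-butyldiphenylsilyloxy)methyl]-4,8,20-trimethylhenicosa-4,8,12,15,19-pentaenoic acid
Product: 29 (4Z,8E,12Z,15E)-12-[(tert-butyldiphenylsilyloxy)methyl]-16-(hydroxymethyl)-4,8,20-trimethylhenicosa-4,8,12,15,19-pentaenoic acid
Conditions: AcOH–THF–H2O (3:1:1), rt
Reagents that add atoms: none
Why: Aqueous acetic acid hydrolyses the primary TBS ether (C16) while the far more acid-stable TBDPS ether (C21) remains, and no alcohol solvent is present that could esterify the acid.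

**Step 19**
Reactants: 29 (4Z,8E,12Z,15E)-12-[(tert-butyldiphenylsilyloxy)methyl]-16-(hydroxymethyl)-4,8,20-trimethylhenicosa-4,8,12,15,19-pentaenoic acid
Product: 31 18-membered lactone of 29 (ring O–C22–C14–C13–C12=C11–C10–C9–C8=C7–C6–C5–C4=C3–C2–C1=C15–C16; 11Z; 7E; C2 trans to C5; C1=C15 E; C21–OTBDPS; 4-methylpent-3-enyl on C15), via mixed anhydride 30 (not isolated)
Conditions: 2,4,6-trichlorobenzoyl chloride, Et3N, THF, rt; slow addition to DMAP, toluene, 80 °C, about 1 mM
Reagents that add atoms: none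
Why: Yamaguchi macrolactonisation: the mixed anhydride is acylated onto DMAP at the aliphatic carbonyl, and the only free hydroxyl (unhindered primary allylic C16–OH) closes the 18-membered ring under high dilution.

**Step 20**
Reactants: 31 18-membered lactone
Product: 34 (1S,14S,3Z,7E,11Z)-4-[(tert-butyldiphenylsilyloxy)methyl]-8,12-dimethyl-1-(6-methylhepta-1,5-dien-2-yl)cyclotetradeca-3,7,11-triene-14-carboxylic acid (target atom labels), via boron ketene acetal 32 (not isolated), via boron carboxylate 33 (not isolated)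
Conditions: (4S,5S)-2-bromo-4,5-diphenyl-1,3-bis(4-methylphenylsulfonyl)-1,3,2-diazaborolidine (2 equiv, freshly prepared), 1,2,2,6,6-pentamethylpiperidine (4 equiv), CH2Cl2, −78 °C, then 4 °C, 48 h; pH 7 buffer
Reagents that add atoms: none
Why: The bromoborane and the hindered amine convert the lactone into boron ketene acetal 32 (C13 anti to the ring oxygen), which undergoes a concerted suprafacial [3,3]-sigmatropic shift across C14=C22–O–C16–C15=C1 through a transannular chair. The closest known reaction type is the enantioselective ester enolate (Ireland–Claisen type) ring contraction of macrolactones with chiral diazaborolidine bromides. The 14-membered ring is closed by contraction, not by end-to-end cyclisation: C1–C14 forms inside the 18-membered ring while O–C16 breaks, leaving C22 and the C15=C16 methylene exocyclic. The C1 stereocentre is controlled by the enolate face left open by the (S,S)-sulfonamide ligand on boron, relayed through one chair in which the E geometry of C1=C15 places C2 equatorial; C14 follows from the enolate geometry, is expected trans to the C1 substituent, and is erased in step 21. The step needs enolisation at C14 only, chair over boat, and absolute facial control; the single ester with one α-methylene secures the first, the E trisubstituted olefin in a flexible ring the second, the reagent the third.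

**Step 21**
Reactants: 34 ring-contracted acid
Product: 36 (1R,3Z,7E,11Z)-4-[(tert-butyldiphenylsilyloxy)methyl]-8,12-dimethyl-1-(6-methylhepta-1,5-dien-2-yl)cyclotetradeca-3,7,11-triene, via Barton ester 35 (not isolated)
Conditions: 2,2′-dithiobis(pyridine N-oxide), n-Bu3P, THF, 0 °C, dark; then t-BuSH (excess), tungsten lamp, rt
Reagents that add atoms: none
Why: Barton decarboxylation: the thiohydroxamate ester fragments under visible light to the C14 radical with loss of CO2, and concentrated thiol transfers hydrogen faster than the radical can add to neighbouring olefins, so C14 becomes CH2 and the C1 stereocentre, which is not part of the radical, is kept.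

**Step 22**
Reactants: 36 silyl ether of the target
Product: 37 target, (1R,3Z,7E,11Z)-4-(hydroxymethyl)-8,12-dimethyl-1-(6-methylhepta-1,5-dien-2-yl)cyclotetradeca-3,7,11-triene
Conditions: Bu4NF, THF, 0 °C → rt
Reagents that add atoms: none
Why: Fluoride-induced Si–O cleavage frees the primary allylic alcohol under conditions that touch neither the olefins nor the stereocentre.

**Compound list**

1 | 5-bromo-2-methylpent-2-ene | CC(C)=CCCBr | starting material
2 | (E)-5-bromo-2-methylpent-2-en-1-ol | OC/C(C)=C/CCBr | intermediate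
3 | (E)-(5-bromo-2-methylpent-2-enyloxy)triethylsilane | CC[Si](CC)(CC)OC/C(C)=C/CCBr | intermediate
4 | propargyl alcohol | C#CCO | starting material
5 | 3-bromo-1-(trimethylsilyl)prop-1-yne | C[Si](C)(C)C#CCBr | starting material
6 | (E)-[4-methyl-5-(triethylsilyloxy)pent-3-enyl]magnesium bromide | CC[Si](CC)(CC)OC/C(C)=C/CC[Mg]Br | intermediate (not isolated)
7 | bromomagnesium alkoxide of the (Z)-3-bromomagnesio-2-alkylallyl alcohol (Mg on C3 cis to C21–O) | CC[Si](CC)(CC)OC/C(C)=C/CC/C(CO[Mg]Br)=C/[Mg]Br | intermediate (not isolated)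
8 | (2Z)-2-[(3E)-4-methyl-5-(triethylsilyloxy)pent-3-enyl]-6-(trimethylsilyl)hex-2-en-5-yn-1-ol | C[Si](C)(C)C#CC/C=C(\CO)CC/C=C(C)/CO[Si](CC)(CC)CC | intermediate
9 | (2Z)-1-(tert-butyldiphenylsilyloxy)-2-[(3E)-4-methyl-5-(triethylsilyloxy)pent-3-enyl]-6-(trimethylsilyl)hex-2-en-5-yne | C[Si](C)(C)C#CC/C=C(\CO[Si](c1ccccc1)(c1ccccc1)C(C)(C)C)CC/C=C(C)/CO[Si](CC)(CC)CC | intermediate
10 | (2Z)-1-(tert-butyldiphenylsilyloxy)-2-[(3E)-4-methyl-5-(triethylsilyloxy)pent-3-enyl]hex-2-en-5-yne | C#CC/C=C(\CO[Si](c1ccccc1)(c1ccccc1)C(C)(C)C)CC/C=C(C)/CO[Si](CC)(CC)CC | intermediate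
11 | lithium acetylide of 10 | [Li]C#CC/C=C(\CO[Si](c1ccccc1)(c1ccccc1)C(C)(C)C)CC/C=C(C)/CO[Si](CC)(CC)CC | intermediate (not isolated)
12 | (5Z)-7-(tert-butyldiphenylsilyloxy)-6-[(3E)-4-methyl-5-(triethylsilyloxy)pent-3-enyl]hept-5-en-2-yn-1-ol | OCC#CC/C=C(\CO[Si](c1ccccc1)(c1ccccc1)C(C)(C)C)CC/C=C(C)/CO[Si](CC)(CC)CC | intermediate
13 | (4-methylpent-3-enyl)magnesium bromide | CC(C)=CCC[Mg]Br | intermediate (not isolated)
14 | bromomagnesium alkoxide of the C1-magnesiated allylic alcohol (Mg on C1 cis to C16–O) | CC(C)=CCC/C(CO[Mg]Br)=C(/[Mg]Br)C/C=C(\CO[Si](c1ccccc1)(c1ccccc1)C(C)(C)C)CC/C=C(C)/CO[Si](CC)(CC)CC | intermediate (not isolated)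
15 | (2E,5Z)-7-(tert-butyldiphenylsilyloxy)-2-(4-methylpent-3-enyl)-6-[(3E)-4-methyl-5-(triethylsilyloxy)pent-3-enyl]hepta-2,5-dien-1-ol | CC(C)=CCC/C(CO)=C\C/C=C(\CO[Si](c1ccccc1)(c1ccccc1)C(C)(C)C)CC/C=C(C)/CO[Si](CC)(CC)CC | intermediate
16 | (2E,5Z)-1-(tert-butyldimethylsilyloxy)-7-(tert-butyldiphenylsilyloxy)-2-(4-methylpent-3-enyl)-6-[(3E)-4-methyl-5-(triethylsilyloxy)pent-3-enyl]hepta-2,5-diene | CC(C)=CCC/C(CO[Si](C)(C)C(C)(C)C)=C\C/C=C(\CO[Si](c1ccccc1)(c1ccccc1)C(C)(C)C)CC/C=C(C)/CO[Si](CC)(CC)CC | intermediate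
17 | (2E,6Z,9E)-10-[(tert-butyldimethylsilyloxy)methyl]-6-[(tert-butyldiphenylsilyloxy)methyl]-2,14-dimethylpentadeca-2,6,9,13-tetraen-1-ol | CC(C)=CCC/C(CO[Si](C)(C)C(C)(C)C)=C\C/C=C(\CO[Si](c1ccccc1)(c1ccccc1)C(C)(C)C)CC/C=C(C)/CO | intermediate
18 | (2E,6Z,9E)-1-bromo-10-[(tert-butyldimethylsilyloxy)methyl]-6-[(tert-butyldiphenylsilyloxy)methyl]-2,14-dimethylpentadeca-2,6,9,13-tetraene | CC(C)=CCC/C(CO[Si](C)(C)C(C)(C)C)=C\C/C=C(\CO[Si](c1ccccc1)(c1ccccc1)C(C)(C)C)CC/C=C(C)/CBr | intermediate
19 | nerol | CC(C)=CCC/C(C)=C\CO | starting material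
20 | neryl chloride | CC(C)=CCC/C(C)=C\CCl | intermediate
21 | neryl phenyl sulfone | CC(C)=CCC/C(C)=C\CS(=O)(=O)c1ccccc1 | intermediate
22 | (Z)-[5-(3,3-dimethyloxiran-2-yl)-3-methylpent-2-enylsulfonyl]benzene (racemic) | CC1(C)OC1CC/C(C)=C\CS(=O)(=O)c1ccccc1 | intermediate
23 | (Z)-2,6-dimethyl-8-(phenylsulfonyl)oct-6-ene-2,3-diol (racemic) | CC(C)(O)C(O)CC/C(C)=C\CS(=O)(=O)c1ccccc1 | intermediate (not isolated)
24 | (Z)-4-methyl-6-(phenylsulfonyl)hex-4-enal | O=CCC/C(C)=C\CS(=O)(=O)c1ccccc1 | intermediate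
25 | (Z)-4-methyl-6-(phenylsulfonyl)hex-4-enoic acid | OC(=O)CC/C(C)=C\CS(=O)(=O)c1ccccc1 | intermediate
26 | dilithio dianion of 25 (carboxylate and C10 carbanion) | [Li+].[Li+].[O-]C(=O)CC/C(C)=C\[CH-]S(=O)(=O)c1ccccc1 | intermediate (not isolated)
27 | (4Z,8E,12Z,15E)-16-[(tert-butyldimethylsilyloxy)methyl]-12-[(tert-butyldiphenylsilyloxy)methyl]-4,8,20-trimethyl-6-(phenylsulfonyl)henicosa-4,8,12,15,19-pentaenoic acid (racemic at C10) | OC(=O)CC/C(C)=C\C(C/C(C)=C/CC/C(CO[Si](c1ccccc1)(c1ccccc1)C(C)(C)C)=C/C/C=C(/CO[Si](C)(C)C(C)(C)C)CCC=C(C)C)S(=O)(=O)c1ccccc1 | intermediate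
28 | (4Z,8E,12Z,15E)-16-[(tert-butyldimethylsilyloxy)methyl]-12-[(tert-butyldiphenylsilyloxy)methyl]-4,8,20-trimethylhenicosa-4,8,12,15,19-pentaenoic acid | OC(=O)CC/C(C)=C\CC/C(C)=C/CC/C(CO[Si](c1ccccc1)(c1ccccc1)C(C)(C)C)=C/C/C=C(/CO[Si](C)(C)C(C)(C)C)CCC=C(C)C | intermediate
29 | (4Z,8E,12Z,15E)-12-[(tert-butyldiphenylsilyloxy)methyl]-16-(hydroxymethyl)-4,8,20-trimethylhenicosa-4,8,12,15,19-pentaenoic acid | OC(=O)CC/C(C)=C\CC/C(C)=C/CC/C(CO[Si](c1ccccc1)(c1ccccc1)C(C)(C)C)=C/C/C=C(/CO)CCC=C(C)C | intermediate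
30 | mixed anhydride of 29 with 2,4,6-trichlorobenzoic acid | O=C(OC(=O)CC/C(C)=C\CC/C(C)=C/CC/C(CO[Si](c1ccccc1)(c1ccccc1)C(C)(C)C)=C/C/C=C(/CO)CCC=C(C)C)c1c(Cl)cc(Cl)cc1Cl | intermediate (not isolated)
31 | 18-membered lactone (C22 carbonyl to C16–O; C21–OTBDPS) | O=C1CC/C(C)=C\CC/C(C)=C/CC/C(CO[Si](c2ccccc2)(c2ccccc2)C(C)(C)C)=C/C/C=C(\CCC=C(C)C)CO1 | intermediate (key-step precursor)
32 | boron ketene acetal of 31 with the (4S,5S)-diazaborolidine (C13 anti to ring oxygen) | Cc1ccc(cc1)S(=O)(=O)N1B(O/C2=C\C/C(C)=C\CC/C(C)=C/CC/C(CO[Si](c3ccccc3)(c3ccccc3)C(C)(C)C)=C/C/C=C(\CCC=C(C)C)CO2)N(S(=O)(=O)c3ccc(C)cc3)[C@@H](c3ccccc3)[C@@H]1c1ccccc1 | intermediate (not isolated)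
33 | boron carboxylate of 34 | C=C(CCC=C(C)C)[C@H]1C/C=C(\CO[Si](c2ccccc2)(c2ccccc2)C(C)(C)C)CC/C=C(\C)CC/C=C(/C)C[C@@H]1C(=O)OB1N(S(=O)(=O)c2ccc(C)cc2)[C@@H](c2ccccc2)[C@H](c2ccccc2)N1S(=O)(=O)c1ccc(C)cc1 | intermediate (not isolated)
34 | (1S,14S,3Z,7E,11Z)-4-[(tert-butyldiphenylsilyloxy)methyl]-8,12-dimethyl-1-(6-methylhepta-1,5-dien-2-yl)cyclotetradeca-3,7,11-triene-14-carboxylic acid | C=C(CCC=C(C)C)[C@H]1C/C=C(\CO[Si](c2ccccc2)(c2ccccc2)C(C)(C)C)CC/C=C(\C)CC/C=C(/C)C[C@@H]1C(=O)O | intermediate (key-step product)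
35 | Barton ester of 34 (2-thioxopyridin-1(2H)-yl ester) | C=C(CCC=C(C)C)[C@H]1C/C=C(\CO[Si](c2ccccc2)(c2ccccc2)C(C)(C)C)CC/C=C(\C)CC/C=C(/C)C[C@@H]1C(=O)ON1C=CC=CC1=S | intermediate (not isolated)
36 | (1R,3Z,7E,11Z)-4-[(tert-butyldiphenylsilyloxy)methyl]-8,12-dimethyl-1-(6-methylhepta-1,5-dien-2-yl)cyclotetradeca-3,7,11-triene | C=C(CCC=C(C)C)[C@H]1C/C=C(\CO[Si](c2ccccc2)(c2ccccc2)C(C)(C)C)CC/C=C(\C)CC/C=C(/C)CC1 | intermediate
37 | (1R,3Z,7E,11Z)-4-(hydroxymethyl)-8,12-dimethyl-1-(6-methylhepta-1,5-dien-2-yl)cyclotetradeca-3,7,11-triene | C=C(CCC=C(C)C)[C@H]1C/C=C(\CO)CC/C=C(\C)CC/C=C(/C)CC1 | target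

**Step count.** 22 steps in total. Longest linear sequence: 17 steps (steps 1–10, then 16–22, from compound 1). The nerol branch (steps 11–15) joins at step 16.

**Steps most likely to fail**

Step 20. Enolisation of the macrolactone by the hindered bromoborane may be incomplete, or the rearrangement may leak through a boat array or the other enolate geometry, which would lower conversion and enantiomeric purity. The fallback gives up reagent control and resolves afterwards. It sets out from lactone 31: LiN(SiMe3)2 and Me3SiCl–Et3N in THF at −78 °C give silyl ketene acetal F1, which on warming to 65 °C should rearrange (classical Ireland–Claisen) to trimethylsilyl ester F2; dilute acid work-up gives racemic acid F3, and preparative chromatography on a chiral stationary phase separates the enantiomers. The route is rejoined at acid 34.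

Step 7. Slow addition to the internal alkyne, β-hydride reduction by the alkyl Grignard reagent, or deprotonation at the doubly activated C2 methylene may erode yield or regiochemistry. The fallback separates hydrometalation from C–C bond formation. It sets out from alkynol 12: anti-hydroalumination with LiAlH4 and catalytic AlCl3 in THF at 0 °C, followed by I2 at −78 °C, should give (2Z,5Z)-2-iodo allylic alcohol F4 with iodine on C15 cis to C2. Negishi coupling with (4-methylpent-3-enyl)zinc bromide (from 13 and ZnBr2) and Pd(dppf)Cl2 in THF replaces iodine with retention. The route is rejoined at allylic alcohol 15.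

Step 16. The carboxylate–carbanion dianion may aggregate or dissolve poorly, and proton transfer or O-alkylation of the carboxylate may compete with C-alkylation. The fallback carries C22 at the aldehyde oxidation level so that a simple monoanion is alkylated. It sets out from aldehyde 24 and bromide 18: HC(OMe)3, MeOH and PPTS give dimethyl acetal F5; n-BuLi in THF–DMPU at −78 °C gives lithio sulfone F6, which is alkylated by 18 to coupled sulfone acetal F7; PdCl2(dppp) and LiBHEt3 give acetal F8; AcOH–THF–H2O hydrolyses the acetal and the C16 TBS ether together to hydroxy aldehyde F9; Pinnick oxidation (NaClO2, NaH2PO4, 2-methylbut-2-ene) then gives the acid. The route is rejoined at seco acid 29.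

**Further compounds**

F1 | step 20 | trimethylsilyl ketene acetal of lactone 31 | C[Si](C)(C)OC1=CC/C(C)=C\CC/C(C)=C/CC/C(CO[Si](c2ccccc2)(c2ccccc2)C(C)(C)C)=C/C/C=C(\CCC=C(C)C)CO1
F2 | step 20 | trimethylsilyl ester of the racemic ring-contracted acid | C=C(CCC=C(C)C)C1C/C=C(\CO[Si](c2ccccc2)(c2ccccc2)C(C)(C)C)CC/C=C(\C)CC/C=C(/C)CC1C(=O)O[Si](C)(C)C
F3 | step 20 | racemic (1S*,14S*) ring-contracted acid | C=C(CCC=C(C)C)C1C/C=C(\CO[Si](c2ccccc2)(c2ccccc2)C(C)(C)C)CC/C=C(\C)CC/C=C(/C)CC1C(=O)O
F4 | step 7 | (2Z,5Z)-7-(tert-butyldiphenylsilyloxy)-2-iodo-6-[(3E)-4-methyl-5-(triethylsilyloxy)pent-3-enyl]hepta-2,5-dien-1-ol | OC/C(I)=C/C/C=C(\CO[Si](c1ccccc1)(c1ccccc1)C(C)(C)C)CC/C=C(C)/CO[Si](CC)(CC)CC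
F5 | step 16 | (Z)-(6,6-dimethoxy-3-methylhex-2-enylsulfonyl)benzene | COC(OC)CC/C(C)=C\CS(=O)(=O)c1ccccc1
F6 | step 16 | lithio derivative of F5 at C10 | [Li+].COC(OC)CC/C(C)=C\[CH-]S(=O)(=O)c1ccccc1
F7 | step 16 | coupled sulfone dimethyl acetal (C22 acetal; C10 sulfone; C16–OTBS; C21–OTBDPS) | COC(OC)CC/C(C)=C\C(C/C(C)=C/CC/C(CO[Si](c1ccccc1)(c1ccccc1)C(C)(C)C)=C/C/C=C(/CO[Si](C)(C)C(C)(C)C)CCC=C(C)C)S(=O)(=O)c1ccccc1
F8 | step 16 | desulfonylated dimethyl acetal | COC(OC)CC/C(C)=C\CC/C(C)=C/CC/C(CO[Si](c1ccccc1)(c1ccccc1)C(C)(C)C)=C/C/C=C(/CO[Si](C)(C)C(C)(C)C)CCC=C(C)C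
F9 | step 16 | (4Z,8E,12Z,15E)-12-[(tert-butyldiphenylsilyloxy)methyl]-16-(hydroxymethyl)-4,8,20-trimethylhenicosa-4,8,12,15,19-pentaenal | O=CCC/C(C)=C\CC/C(C)=C/CC/C(CO[Si](c1ccccc1)(c1ccccc1)C(C)(C)C)=C/C/C=C(/CO)CCC=C(C)C
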